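**Strategy.** The route rests on disconnecting the C2–C1′ bond: a rhodium-catalysed enantioselective 1,4-addition of a 3,5-dioxygenated arylboronic acid to a 6-geranyl-5,7-dioxygenated chromone. In one operation this joins ring B to the A/C bicycle and sets the only stereocentre, C2, under neutral conditions that should not open the pyranone. The feature exploited is that C2 is the β-carbon of the vinylogous ester O1–C2=C3–C4=O, and that C6 lies para to O1. The chromone therefore grows from a C2v-symmetric 4-geranyl-3,5-dioxygenated phenol in which either ortho carbon becomes C4a, so no 6-/8-geranyl ambiguity can arise.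

Key step: step 8

Abbreviations: geranyl = (2E)-3,7-dimethylocta-2,6-dien-1-yl; MOM = methoxymethyl; pin = pinacolato; MeO-F12-BIPHEP = 2,2′-bis[bis(3,4,5-trifluorophenyl)phosphino]-6,6′-dimethoxy-1,1′-biphenyl.

Assumption: the (S)-ligand is written in step 8 on the premise that, as with (S)-biaryl bisphosphines in rhodium-catalysed 1,4-additions to cyclic enones, it exposes the Re face of C2 (giving 2S); should a trial on a model chromone show the opposite sense, the (R)-ligand is used.

**Route**

Step 1
Reactants: 1 resorcinol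
Product: 2 1,3-bis(methoxymethoxy)benzene
Conditions: NaH (2.5 equiv), MOMCl (2.5 equiv), DMF, 0 °C to rt
Reagents that add atoms: chloromethyl methyl ether (MOMCl), COCCl
Why: O-alkylation of both phenoxides by the reactive α-chloro ether (Williamson-type acetal formation) should give the bis-MOM ether, whose acetal oxygens later direct metalation.

Step 2
Reactants: 2 1,3-bis(methoxymethoxy)benzene; 3 geranyl bromide
Product: 5 2-geranyl-1,3-bis(methoxymethoxy)benzene, via aryllithium 4 (not isolated)
Conditions: n-BuLi (1.1 equiv), THF, 0 °C to rt; CuI (10 mol %), then 3, −78 °C to rt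
Reagents that add atoms: none
Why: Directed ortho-metalation should occur at C2 between the two coordinating OMOM groups, and copper-assisted SN2 allylation of the aryllithium by the primary allylic bromide joins the chain through its C1 with the E-alkene untouched.

Step 3
Reactants: 5 2-geranyl-1,3-bis(methoxymethoxy)benzene
Product: 7 4-geranyl-3,5-bis(methoxymethoxy)phenol, via boronate 6 (not isolated)
Conditions: [Ir(OMe)(cod)]2 (1.5 mol %), dtbpy (3 mol %), B2pin2 (0.6 equiv), THF, 60 °C; then 30% H2O2, aq NaOH, THF, 0 °C to rt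
Reagents that add atoms: hydrogen peroxide, OO; bis(pinacolato)diboron, CC1(C)OB(OC1(C)C)B1OC(C)(C)C(C)(C)O1 (boron is carried only in intermediate 6)
Why: Iridium-catalysed aromatic C–H borylation is sterically controlled, so the 1,2,3-trisubstituted ring should react only at C5 (meta to both OMOM groups, para to geranyl), and alkaline peroxide oxidation of the C–B bond then gives the C2v-symmetric phenol without touching the trisubstituted alkenes.

Step 4
Reactants: 7 4-geranyl-3,5-bis(methoxymethoxy)phenol
Product: 8 3-geranyl-6-hydroxy-2,4-bis(methoxymethoxy)benzaldehyde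
Conditions: MgCl2 (2 equiv), Et3N (4 equiv), (CH2O)n (6 equiv), MeCN, reflux
Reagents that add atoms: formaldehyde (as paraformaldehyde), C=O
Why: Magnesium-mediated ortho-formylation of phenols (Casnati–Skattebøl reaction) delivers formaldehyde within the magnesium phenoxide chelate only ortho to the free OH, and since the two ortho carbons of 7 are equivalent a single aldehyde should form.

Step 5
Reactants: 8 3-geranyl-6-hydroxy-2,4-bis(methoxymethoxy)benzaldehyde
Product: 9 1-[3-geranyl-6-hydroxy-2,4-bis(methoxymethoxy)phenyl]prop-2-yn-1-ol (racemic)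
Conditions: HC≡CMgBr (3 equiv), THF, −20 to 0 °C; aq NH4Cl; crude product used directly
Reagents that add atoms: ethynylmagnesium bromide, C#C[Mg]Br
Why: Grignard 1,2-addition of the alkynyl nucleophile to the aldehyde (the first equivalent deprotonates the phenol) should give the propargylic alcohol, whose new stereocentre is irrelevant because it is oxidised in step 6.

Step 6
Reactants: 9 1-[3-geranyl-6-hydroxy-2,4-bis(methoxymethoxy)phenyl]prop-2-yn-1-ol
Product: 11 6-geranyl-5,7-bis(methoxymethoxy)-4H-chromen-4-one, via ynone 10 (not isolated)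
Conditions: MnO2 (15 equiv), CH2Cl2, rt; filter; K2CO3 (0.2 equiv), acetone, rt
Reagents that add atoms: none
Why: MnO2 oxidation of the benzylic/propargylic alcohol gives the o-hydroxyaryl ynone, and the phenoxide then closes the pyranone by 6-endo-dig oxa-Michael addition to the terminal alkyne carbon, the established passage from such ynones to chromones.

Step 7
Reactants: 2 1,3-bis(methoxymethoxy)benzene
Product: 13 [3,5-bis(methoxymethoxy)phenyl]boronic acid, via boronate 12 (not isolated)
Conditions: [Ir(OMe)(cod)]2 (1 mol %), dtbpy (2 mol %), B2pin2 (0.6 equiv), THF, 80 °C; then NaIO4, NH4OAc, acetone/H2O, rt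
Reagents that add atoms: bis(pinacolato)diboron, CC1(C)OB(OC1(C)C)B1OC(C)(C)C(C)(C)O1; water, O
Why: Sterically controlled iridium-catalysed C–H borylation of the 1,3-disubstituted arene should take place at C5, the only C–H not ortho to a substituent, and periodate cleavage of the pinacol ester then frees the boronic acid under buffered conditions that spare the acetals.

Step 8
Reactants: 11 6-geranyl-5,7-bis(methoxymethoxy)-4H-chromen-4-one; 13 [3,5-bis(methoxymethoxy)phenyl]boronic acid
Product: 14 (2S)-2-[3,5-bis(methoxymethoxy)phenyl]-6-geranyl-5,7-bis(methoxymethoxy)-2,3-dihydro-4H-chromen-4-one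
Conditions: [Rh(OH)((S)-MeO-F12-BIPHEP)]2 (3 mol % Rh), 13 (3 equiv), CH2Cl2/H2O (10:1), 20 °C
Reagents that add atoms: none
Why: Transmetalation of 13 to the hydroxorhodium(I) bisphosphine complex gives an aryl–rhodium species that coordinates the C2=C3 bond of 11 and inserts it with the aryl group delivered to C2, the β-carbon of the vinylogous ester, and the resulting oxa-π-allyl rhodium enolate is protonated by water, which regenerates Rh–OH. The closest known reaction type is the Hayashi–Miyaura rhodium-catalysed asymmetric 1,4-addition of arylboronic acids, which has been applied to chromones to give flavanones. No ring is closed, since the pyranone is already in place and only the exocyclic C2–C1′ bond is formed. The single new stereocentre C2 is set by catalyst control, the atropisomeric bisphosphine leaving the Re face of C2 open to the migrating aryl group so that the 2S product should result. The step needs 1,4- over 1,2-addition and protonation of the enolate in preference to β-aryloxide elimination (ring opening to a chalcone that would re-close racemically); the soft aryl–rhodium nucleophile secures the first, and the base-free aqueous medium, the electron-poor ligand and the absence of any free phenol in 11 secure the second. The trisubstituted alkenes of the geranyl chain are not conjugated acceptors and should not insert.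

Step 9
Reactants: 14 (2S)-2-[3,5-bis(methoxymethoxy)phenyl]-6-geranyl-5,7-bis(methoxymethoxy)-2,3-dihydro-4H-chromen-4-one
Product: 15 Schizolaenone C [(2S)-2-(3,5-dihydroxyphenyl)-6-geranyl-5,7-dihydroxy-2,3-dihydro-4H-chromen-4-one]
Conditions: 3 M aq HCl/MeOH, 40–50 °C, stopped at full conversion
Reagents that add atoms: none
Why: Acid-catalysed transacetalisation of the four aryl MOM ethers to methanol should release the phenols without involving C2, the conditions being kept mild so that the geranyl alkenes are not protonated.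

**Compound list**

1 | resorcinol (benzene-1,3-diol) | Oc1cccc(O)c1 | starting material
2 | 1,3-bis(methoxymethoxy)benzene | COCOc1cccc(OCOC)c1 | intermediate
3 | geranyl bromide [(2E)-1-bromo-3,7-dimethylocta-2,6-diene] | CC(C)=CCC/C(C)=C/CBr | starting material
4 | [2,6-bis(methoxymethoxy)phenyl]lithium | [Li]c1c(OCOC)cccc1OCOC | intermediate
5 | 2-geranyl-1,3-bis(methoxymethoxy)benzene | CC(C)=CCC/C(C)=C/Cc1c(OCOC)cccc1OCOC | intermediate
6 | 2-[4-geranyl-3,5-bis(methoxymethoxy)phenyl]-4,4,5,5-tetramethyl-1,3,2-dioxaborolane | CC(C)=CCC/C(C)=C/Cc1c(OCOC)cc(B2OC(C)(C)C(C)(C)O2)cc1OCOC | intermediate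
7 | 4-geranyl-3,5-bis(methoxymethoxy)phenol | CC(C)=CCC/C(C)=C/Cc1c(OCOC)cc(O)cc1OCOC | intermediate
8 | 3-geranyl-6-hydroxy-2,4-bis(methoxymethoxy)benzaldehyde | CC(C)=CCC/C(C)=C/Cc1c(OCOC)cc(O)c(C=O)c1OCOC | intermediate
9 | 1-[3-geranyl-6-hydroxy-2,4-bis(methoxymethoxy)phenyl]prop-2-yn-1-ol (racemic) | CC(C)=CCC/C(C)=C/Cc1c(OCOC)cc(O)c(C(O)C#C)c1OCOC | intermediate
10 | 1-[3-geranyl-6-hydroxy-2,4-bis(methoxymethoxy)phenyl]prop-2-yn-1-one | CC(C)=CCC/C(C)=C/Cc1c(OCOC)cc(O)c(C(=O)C#C)c1OCOC | intermediate
11 | 6-geranyl-5,7-bis(methoxymethoxy)-4H-chromen-4-one | CC(C)=CCC/C(C)=C/Cc1c(OCOC)cc2occc(=O)c2c1OCOC | intermediate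
12 | 2-[3,5-bis(methoxymethoxy)phenyl]-4,4,5,5-tetramethyl-1,3,2-dioxaborolane | COCOc1cc(OCOC)cc(B2OC(C)(C)C(C)(C)O2)c1 | intermediate
13 | [3,5-bis(methoxymethoxy)phenyl]boronic acid | COCOc1cc(OCOC)cc(B(O)O)c1 | intermediate
14 | (2S)-2-[3,5-bis(methoxymethoxy)phenyl]-6-geranyl-5,7-bis(methoxymethoxy)-2,3-dihydro-4H-chromen-4-one | CC(C)=CCC/C(C)=C/Cc1c(OCOC)cc2c(c1OCOC)C(=O)C[C@@H](c1cc(OCOC)cc(OCOC)c1)O2 | intermediate
15 | Schizolaenone C: (2S)-2-(3,5-dihydroxyphenyl)-6-geranyl-5,7-dihydroxy-2,3-dihydro-4H-chromen-4-one | CC(C)=CCC/C(C)=C/Cc1c(O)cc2c(c1O)C(=O)C[C@@H](c1cc(O)cc(O)c1)O2 | target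

**Step count and risk**

Total step count: 9. Longest linear sequence: 8 (steps 1–6, 8 and 9); step 7 is the side branch.

Steps most likely to fail:

1. Step 8. The rhodium enolate may undergo β-aryloxide elimination (ring opening), insertion into the electron-rich 5-alkoxychromone may be slow enough for protodeboronation to compete, or facial discrimination may be insufficient. The fallback sets out from 8 and returns at 14, and replaces the C2–C1′ bond formation by the classical O1–C2 closure followed by resolution.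
   - Methylmagnesium bromide adds to aldehyde 8 to give 1-[3-geranyl-6-hydroxy-2,4-bis(methoxymethoxy)phenyl]ethanol F1, which MnO2 oxidises to 1-[3-geranyl-6-hydroxy-2,4-bis(methoxymethoxy)phenyl]ethanone F2.
   - Claisen–Schmidt condensation (KOH, EtOH) with 3,5-bis(methoxymethoxy)benzaldehyde F3 (from commercial 3,5-dihydroxybenzaldehyde, MOMCl and NaH) gives the 2′-hydroxychalcone (2E)-3-[3,5-bis(methoxymethoxy)phenyl]-1-[3-geranyl-6-hydroxy-2,4-bis(methoxymethoxy)phenyl]prop-2-en-1-one F4.
   - The only free phenol of F4 is the one para to geranyl, so oxa-Michael closure (NaOAc, EtOH, reflux) can give only the 6-geranyl flavanone, as the racemate rac-2-[3,5-bis(methoxymethoxy)phenyl]-6-geranyl-5,7-bis(methoxymethoxy)-2,3-dihydro-4H-chromen-4-one F5.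
   - Kinetic resolution by asymmetric transfer hydrogenation (Cp*Rh–TsDPEN chloride, HCO2H/Et3N) uses the catalyst antipode that reduces the 2R ketone to the cis alcohol (2R,4R)-2-[3,5-bis(methoxymethoxy)phenyl]-6-geranyl-5,7-bis(methoxymethoxy)chroman-4-ol F6. The unreduced 2S ketone that remains is 14.

2. Step 3. Iridium boryl or hydride species may attack the geranyl chain (vinylic or allylic borylation, hydroboration, alkene migration) faster than the hindered, electron-rich arene C–H. The fallback sets out from 13 and returns at 7, and installs the oxygen before the chain.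
   - Oxidation of boronic acid 13 (H2O2, aq NaOH) gives 3,5-bis(methoxymethoxy)phenol F7, which is silylated (TIPSCl, imidazole, DMF) to [3,5-bis(methoxymethoxy)phenoxy]tri(propan-2-yl)silane F8.
   - Directed ortho-metalation (n-BuLi, THF, 0 °C) should take place between the two OMOM groups, para to the bulky non-coordinating silyloxy group, to give {2,6-bis(methoxymethoxy)-4-[tri(propan-2-yl)silyloxy]phenyl}lithium F9.
   - Allylation of F9 with geranyl bromide 3 (CuI cat.) gives [4-geranyl-3,5-bis(methoxymethoxy)phenoxy]tri(propan-2-yl)silane F10, and TBAF (THF, 0 °C) then frees phenol 7.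

3. Step 9. Once the 5-OH is free, acid may promote ring opening to the chalcone and re-closure (loss of configuration at C2 and drift of the chain from C6 to C8), and the phenols flanking the geranyl group may add to its protonated alkene. The fallback sets out from 11 (and from 1 for the boron partner) and returns at 15; it moves the acid step to a compound that has no stereocentre and cannot ring-open, and ends with a fluoride desilylation.
   - HCl/MeOH on chromone 11 gives 6-geranyl-5,7-dihydroxy-4H-chromen-4-one F11, which is silylated (TBSOTf, 2,6-lutidine, CH2Cl2) to 5,7-bis[(tert-butyldimethylsilyl)oxy]-6-geranyl-4H-chromen-4-one F12.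
   - Resorcinol 1 is silylated (TBSCl, imidazole) to 1,3-bis[(tert-butyldimethylsilyl)oxy]benzene F13 and converted as in step 7, via 2-{3,5-bis[(tert-butyldimethylsilyl)oxy]phenyl}-4,4,5,5-tetramethyl-1,3,2-dioxaborolane F14, into {3,5-bis[(tert-butyldimethylsilyl)oxy]phenyl}boronic acid F15.
   - The rhodium-catalysed addition of F15 to F12 under the conditions of step 8 gives (2S)-2-{3,5-bis[(tert-butyldimethylsilyl)oxy]phenyl}-5,7-bis[(tert-butyldimethylsilyl)oxy]-6-geranyl-2,3-dihydro-4H-chromen-4-one F16.
   - Et3N·3HF (THF, 0 °C to rt) removes the four silyl groups under nearly neutral conditions to give 15.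

**Further compounds**

F1 | step 8 | 1-[3-geranyl-6-hydroxy-2,4-bis(methoxymethoxy)phenyl]ethanol (racemic) | CC(C)=CCC/C(C)=C/Cc1c(OCOC)cc(O)c(C(C)O)c1OCOC
F2 | step 8 | 1-[3-geranyl-6-hydroxy-2,4-bis(methoxymethoxy)phenyl]ethanone | CC(C)=CCC/C(C)=C/Cc1c(OCOC)cc(O)c(C(C)=O)c1OCOC
F3 | step 8 | 3,5-bis(methoxymethoxy)benzaldehyde | COCOc1cc(C=O)cc(OCOC)c1
F4 | step 8 | (2E)-3-[3,5-bis(methoxymethoxy)phenyl]-1-[3-geranyl-6-hydroxy-2,4-bis(methoxymethoxy)phenyl]prop-2-en-1-one | CC(C)=CCC/C(C)=C/Cc1c(OCOC)cc(O)c(C(=O)/C=C/c2cc(OCOC)cc(OCOC)c2)c1OCOC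
F5 | step 8 | rac-2-[3,5-bis(methoxymethoxy)phenyl]-6-geranyl-5,7-bis(methoxymethoxy)-2,3-dihydro-4H-chromen-4-one | CC(C)=CCC/C(C)=C/Cc1c(OCOC)cc2c(c1OCOC)C(=O)CC(c1cc(OCOC)cc(OCOC)c1)O2
F6 | step 8 | (2R,4R)-2-[3,5-bis(methoxymethoxy)phenyl]-6-geranyl-5,7-bis(methoxymethoxy)chroman-4-ol | CC(C)=CCC/C(C)=C/Cc1c(OCOC)cc2c(c1OCOC)[C@H](O)C[C@H](c1cc(OCOC)cc(OCOC)c1)O2
F7 | step 3 | 3,5-bis(methoxymethoxy)phenol | COCOc1cc(O)cc(OCOC)c1
F8 | step 3 | [3,5-bis(methoxymethoxy)phenoxy]tri(propan-2-yl)silane | COCOc1cc(O[Si](C(C)C)(C(C)C)C(C)C)cc(OCOC)c1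
F9 | step 3 | {2,6-bis(methoxymethoxy)-4-[tri(propan-2-yl)silyloxy]phenyl}lithium | [Li]c1c(OCOC)cc(O[Si](C(C)C)(C(C)C)C(C)C)cc1OCOC
F10 | step 3 | [4-geranyl-3,5-bis(methoxymethoxy)phenoxy]tri(propan-2-yl)silane | CC(C)=CCC/C(C)=C/Cc1c(OCOC)cc(O[Si](C(C)C)(C(C)C)C(C)C)cc1OCOC
F11 | step 9 | 6-geranyl-5,7-dihydroxy-4H-chromen-4-one | CC(C)=CCC/C(C)=C/Cc1c(O)cc2occc(=O)c2c1O
F12 | step 9 | 5,7-bis[(tert-butyldimethylsilyl)oxy]-6-geranyl-4H-chromen-4-one | CC(C)=CCC/C(C)=C/Cc1c(O[Si](C)(C)C(C)(C)C)cc2occc(=O)c2c1O[Si](C)(C)C(C)(C)C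
F13 | step 9 | 1,3-bis[(tert-butyldimethylsilyl)oxy]benzene | CC(C)(C)[Si](C)(C)Oc1cccc(O[Si](C)(C)C(C)(C)C)c1
F14 | step 9 | 2-{3,5-bis[(tert-butyldimethylsilyl)oxy]phenyl}-4,4,5,5-tetramethyl-1,3,2-dioxaborolane | CC(C)(C)[Si](C)(C)Oc1cc(O[Si](C)(C)C(C)(C)C)cc(B2OC(C)(C)C(C)(C)O2)c1
F15 | step 9 | {3,5-bis[(tert-butyldimethylsilyl)oxy]phenyl}boronic acid | CC(C)(C)[Si](C)(C)Oc1cc(O[Si](C)(C)C(C)(C)C)cc(B(O)O)c1
F16 | step 9 | (2S)-2-{3,5-bis[(tert-butyldimethylsilyl)oxy]phenyl}-5,7-bis[(tert-butyldimethylsilyl)oxy]-6-geranyl-2,3-dihydro-4H-chromen-4-one | CC(C)=CCC/C(C)=C/Cc1c(O[Si](C)(C)C(C)(C)C)cc2c(c1O[Si](C)(C)C(C)(C)C)C(=O)C[C@@H](c1cc(O[Si](C)(C)C(C)(C)C)cc(O[Si](C)(C)C(C)(C)C)c1)O2
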